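Numbering (daucane): C1 = quaternary C(CH3), C2 = CH–OAc, C3 = CH2, C4 = C(OH)(i-Pr), C5 = ring-fusion CH, C6 = CH–O-aroyl, C7 = CH2, C8(CH3)=C9H, C10 = CH–OBz. Ring A = C1–C5, ring B = C1/C5–C10, and the C1 methyl is β.
Retrosynthesis: cut the three esters, then C4–i-Pr (gives hydroazulen-4-one 16), then C2–C3 and C1–C5 together. The last cut opens both rings to the acyclic epoxy enol silane 14.
Enabling feature: ring A carries oxygen at C2 and C4 (1,3), and C6, next to C5, also carries oxygen. Without i-Pr this is a 3-alkoxycyclopentanone with an α-carbinol arm. That is the adduct of a 2-silyloxyallyl cation C3–C4–C5, unmasked from a C5–C6 epoxide, with a C1=C2 enol ether.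
Forward: one linear chain is built (alkynylation, Stille allylation, carbomagnesiation, vinylic C–O coupling, cross metathesis, epoxidation). Ring B and then ring A close in a single catalytic event, and i-Pr addition and three ordered acylations finish the route.
Stereochemistry: C10 comes from a catalytic asymmetric alkynylation and the C5/C6 epoxide from a catalytic asymmetric epoxidation. C1, C2 and C5 are relayed from these in the key step, and C4 is set by substrate control. Both Z alkenes come from hydroxyl-directed alkyne metalations.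

Key step: step 12

Assumption: the ligand antipodes in steps 3 and 10 are named by analogy with the usual sense of induction of these catalyst families; the mirror-image ligand would be taken if the sense were opposite.

Step 1
Reactants: 1 but-2-yn-1-ol
Product: 3 (Z)-3-iodobut-2-en-1-ol, via cyclic alkenylaluminate 2 (not isolated)
Conditions: Red-Al, THF, 0 °C to rt; then I2, THF, −78 to 0 °C
Reagents that add atoms: iodine, II
Why: Hydroxyl-directed trans-hydroalumination of the propargylic alcohol puts Al on C3 of the butynol inside a five-membered aluminate, and iodinolysis with retention fixes the Z geometry (I cis to CH2OH) that becomes the ring-B alkene.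

Step 2
Reactants: 3 (Z)-3-iodobut-2-en-1-ol
Product: 4 (Z)-3-iodobut-2-enal
Conditions: MnO2, CH2Cl2, rt
Reagents that add atoms: none
Why: Neutral heterogeneous MnO2 allylic oxidation should give the enal without Z/E isomerisation or loss of the alkenyl iodide.

Step 3
Reactants: 4 (Z)-3-iodobut-2-enal
Product: 5 (3S,4Z)-5-iodo-1-(trimethylsilyl)hex-4-en-1-yn-3-ol
Conditions: TMS-acetylene, Me2Zn, (R,R)-ProPhenol (10 mol %), Ph3P=O (20 mol %), toluene, 0 °C
Reagents that add atoms: trimethylsilylacetylene, C#C[Si](C)(C)C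
Why: Catalytic enantioselective 1,2-addition of an alkynylzinc to the enal within the dinuclear zinc–ProPhenol complex sets the C10 carbinol (S), the only stereocentre of the eastern half.

Step 4
Reactants: 5 (3S,4Z)-5-iodo-1-(trimethylsilyl)hex-4-en-1-yn-3-ol
Product: 6 (3S,4Z)-5-methyl-1-(trimethylsilyl)octa-4,7-dien-1-yn-3-ol
Conditions: allyl-SnBu3, Pd2(dba)3 (2.5 mol %), AsPh3 (10 mol %), NMP, rt to 40 °C
Reagents that add atoms: allyltributylstannane, C=CC[Sn](CCCC)(CCCC)CCCC
Why: Stille coupling of the alkenyl iodide retains the Z geometry and tolerates the free alcohol and the silylalkyne, and placing it after the aldehyde stage avoids a base-labile skipped dienal.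

Step 5
Reactants: 6 (3S,4Z)-5-methyl-1-(trimethylsilyl)octa-4,7-dien-1-yn-3-ol
Product: 7 (3S,4Z)-5-methylocta-4,7-dien-1-yn-3-ol
Conditions: K2CO3 (cat.), MeOH, rt
Reagents that add atoms: none
Why: Base-catalysed methanolysis (protodesilylation) of the alkynylsilane frees the terminal alkyne and touches nothing else.

Step 6
Reactants: 7 (3S,4Z)-5-methylocta-4,7-dien-1-yn-3-ol
Product: 9 (1Z,3S,4Z)-1-iodo-2,5-dimethylocta-1,4,7-trien-3-ol, via cyclic alkenylmagnesium alkoxide 8 (not isolated)
Conditions: MeMgBr, CuI (20 mol %), THF, −20 °C to rt; then I2, −78 to 0 °C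
Reagents that add atoms: methylmagnesium bromide, C[Mg]Br; iodine, II
Why: Copper-catalysed alkoxide-directed anti-carbomagnesiation adds CH3 to the internal alkyne carbon (C1) and holds Mg on the terminus (C2) in a five-membered chelate cis to C10, so iodinolysis with retention should give only the (Z)-iodide.

Step 7
Reactants: 9 (1Z,3S,4Z)-1-iodo-2,5-dimethylocta-1,4,7-trien-3-ol
Product: 10 TBS ether of 9
Conditions: TBSCl, imidazole, DMF, rt
Reagents that add atoms: tert-butyldimethylsilyl chloride, CC(C)(C)[Si](C)(C)Cl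
Why: Imidazole-promoted silylation protects the bis-allylic C10 alcohol as a hindered, weakly Lewis-basic ether before the acid-sensitive enol ether is made.

Step 8
Reactants: 10 TBS ether of 9
Product: 11 (1Z,3S,4Z)-3-(TBSO)-1-(4-methoxybenzyloxy)-2,5-dimethylocta-1,4,7-triene
Conditions: PMBOH, CuI (10 mol %), 3,4,7,8-Me4-phenanthroline (20 mol %), Cs2CO3, toluene, 90 °C
Reagents that add atoms: 4-methoxybenzyl alcohol, COc1ccc(CO)cc1
Why: Ullmann-type copper-catalysed vinylic C–O coupling of alkenyl iodides with primary alcohols is stereoretentive, so the contra-thermodynamic (Z)-enol ether (O cis to C10) follows from the (Z)-iodide.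

Step 9
Reactants: 11 (Z)-PMB enol ether with terminal alkene
Product: 12 (3E,6Z,8S,9Z)-8-(TBSO)-10-(4-methoxybenzyloxy)-6,9-dimethyldeca-3,6,9-trien-2-one
Conditions: methyl vinyl ketone, Hoveyda–Grubbs II (5 mol %), 1,4-benzoquinone (10 mol %), CH2Cl2, 40 °C
Reagents that add atoms: methyl vinyl ketone, CC(=O)C=C
Why: Cross metathesis of the only monosubstituted (type I) alkene with the electron-poor type II partner gives the (E)-enone, because the trisubstituted alkene and the trisubstituted enol ether are too hindered to engage the ruthenium carbene.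

Step 10
Reactants: 12 skipped (E)-dienone
Product: 13 (3R,4S,6Z,8S,9Z)-3,4-epoxy-8-(TBSO)-10-(4-methoxybenzyloxy)-6,9-dimethyldeca-6,9-dien-2-one
Conditions: La(Oi-Pr)3/(S)-BINOL/Ph3As=O (10 mol % each), TBHP (decane), 4 Å MS, THF, rt
Reagents that add atoms: tert-butyl hydroperoxide, CC(C)(C)OO
Why: Weitz–Scheffer-type nucleophilic epoxidation by a lanthanum–BINOL peroxide attacks only the electron-poor C5=C6 alkene, the E geometry is carried into the trans-epoxide, and the catalyst selects the face that gives C5 (R)/C6 (S).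

Step 11
Reactants: 13 trans-epoxy ketone
Product: 14 (3R,4S,6Z,8S,9Z)-3,4-epoxy-2-(TESO)-8-(TBSO)-10-(4-methoxybenzyloxy)-6,9-dimethyldeca-1,6,9-triene
Conditions: TESCl, LiHMDS (in situ quench), THF, −78 °C
Reagents that add atoms: triethylsilyl chloride, CC[Si](Cl)(CC)CC
Why: Kinetic deprotonation takes the unhindered methyl group (C3) rather than the oxiranyl C5–H, and in situ O-silylation (silyl enol ether formation) gives the 2-silyloxyallylic epoxide under basic conditions that spare the epoxide and the enol ether.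

Step 12
Reactants: 14 epoxy enol silane
Product: 16 trans-hydroazulen-4-one (1β-CH3; 5α-H; 2α-OPMB; 6α-OTES; 8-CH3; 10β-OTBS), via C2-oxocarbenium triflate 15 (not isolated)
Conditions: TESOTf (10 mol %), CH2Cl2 (0.005 M), −78 °C; then Et3N
Reagents that add atoms: none
Why: Proposed new method: catalytic TESOTf silylates the epoxide oxygen, the C5–O bond (allylic to the enol silane, i.e. a masked 2-silyloxyallyl cation C3–C4–C5) is displaced with inversion by C1 of the (Z)-enol ether, and the C2 oxocarbenium ion 15 is captured at once by the enol-silane terminus C3 with release of TES+, so the whole event is a catalytic isomerisation (formal (3+2) cycloaddition). The closest known reaction types are the silyl-triflate-catalysed inter- and intramolecular (4+3) cycloadditions of epoxy enol silanes with dienes, which transfer the epoxide configuration, and the Lewis-acid (3+2) annulation of 2-silyloxyallyl cations with enol ethers; new here are the tethered enol-ether 2π partner and the seven-membered ring. Ring B closes by a 7-endo-tet epoxide opening (exo with respect to the C1=C2 nucleophile) and ring A by a 5-(enolendo)-exo-trig Mukaiyama-type addition. C5 is set by backside attack on the trans-epoxide (H5/H6 anti, C6–OTES equatorial); C1 is set by a chair-like cycloheptene transition state with both silyloxy groups and the C1=C2 arm equatorial and CH3 axial, its face fixed by A(1,3) strain between the (Z)-OPMB group and C10 (C10–H lies nearest the C1=C2 plane), which gives the trans fusion; C2 is set by suprafacial use of the (Z)-enol ether (OPMB stays cis to C10 and trans to CH3). The step needs attack at C5 rather than C6 (secured by allylic activation), attack by the enol ether rather than by C8=C9 (secured by its far higher nucleophilicity and the strain of the alternative small rings), and C- rather than O-closure (secured by the silylated enol oxygen). Ionisation of the doubly allylic C10–OTBS should be held back by −78 °C, the low catalyst loading and the poor basicity of the hindered silyl ether.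

Step 13
Reactants: 16 trans-hydroazulen-4-one
Product: 17 2α-OPMB-6α-OTES-10β-OTBS-dauc-8-en-4β-ol
Conditions: i-PrMgCl, LaCl3·2LiCl, THF, −20 to 0 °C
Reagents that add atoms: isopropylmagnesium chloride, CC(C)[Mg]Cl
Why: Lanthanide-mediated Grignard 1,2-addition suppresses enolisation, β-elimination and β-hydride reduction, and the nucleophile should enter from the α face because the β face is screened by the axial C1 methyl group, which gives the 4β-OH/4α-i-Pr carbinol.

Step 14
Reactants: 17 2α-OPMB-6α-OTES-10β-OTBS-dauc-8-en-4β-ol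
Product: 18 2α-OPMB-10β-OTBS-dauc-8-ene-4β,6α-diol
Conditions: PPTS (cat.), MeOH/CH2Cl2, 0 °C
Reagents that add atoms: none
Why: Acid-catalysed methanolysis distinguishes silyl ethers by bulk, so the TES ether is cleaved while the TBS ether, the PMB ether and the tertiary alcohol persist.

Step 15
Reactants: 19 4-hydroxybenzoic acid
Product: 21 4-(triisopropylsilyloxy)benzoic acid, via bis-TIPS derivative 20 (not isolated)
Conditions: TIPSCl (2.2 equiv), imidazole, DMF, rt; then THF/1 M HCl (cat.), rt
Reagents that add atoms: triisopropylsilyl chloride, CC(C)[Si](Cl)(C(C)C)C(C)C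
Why: Exhaustive silylation followed by hydrolysis of the far more labile silyl ester gives the phenol-protected acid.

Step 16
Reactants: 18 2α-OPMB-10β-OTBS-dauc-8-ene-4β,6α-diol; 21 4-(triisopropylsilyloxy)benzoic acid
Product: 22 6α-[4-(TIPSO)benzoyloxy]-2α-OPMB-10β-OTBS-dauc-8-en-4β-ol
Conditions: EDC, DMAP, CH2Cl2, rt to 40 °C
Reagents that add atoms: none
Why: Steglich esterification acylates the only free secondary hydroxyl (C6–OH), because the tertiary C4–OH is too hindered to react.

Step 17
Reactants: 22 C6 ester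
Product: 23 6α-[4-(TIPSO)benzoyloxy]-2α-OPMB-dauc-8-ene-4β,10β-diol
Conditions: HF·pyridine, pyridine, THF, 0 °C to rt
Reagents that add atoms: none
Why: Buffered acidic fluoride cleaves the alkyl TBS ether, whereas the aryl TIPS ether (less basic oxygen, bulkier silicon), the ester and the PMB ether should survive.

Step 18
Reactants: 23 C10 alcohol
Product: 24 10β-benzoyloxy-6α-[4-(TIPSO)benzoyloxy]-2α-OPMB-dauc-8-en-4β-ol
Conditions: BzCl, pyridine, DMAP (cat.), CH2Cl2, rt
Reagents that add atoms: benzoyl chloride, O=C(Cl)c1ccccc1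
Why: DMAP-catalysed acylation of the allylic C10–OH proceeds with retention, and doing it while C2–O is still a PMB ether means no acyl migration between C2 and C10 is possible.

Step 19
Reactants: 24 C10 benzoate
Product: 25 10β-benzoyloxy-6α-[4-(TIPSO)benzoyloxy]dauc-8-ene-2α,4β-diol
Conditions: DDQ, CH2Cl2/pH 7 buffer, 0 °C
Reagents that add atoms: none
Why: Oxidative PMB cleavage by DDQ (hydride abstraction, then hydrolysis) is essentially neutral and leaves the esters, the aryl silyl ether, the alkene and the tertiary alcohol alone.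

Step 20
Reactants: 25 C2 alcohol
Product: 26 2α-acetoxy-10β-benzoyloxy-6α-[4-(TIPSO)benzoyloxy]dauc-8-en-4β-ol
Conditions: Ac2O, pyridine, DMAP (cat.), CH2Cl2, 0 °C to rt
Reagents that add atoms: acetic anhydride, CC(=O)OC(C)=O
Why: Fast DMAP-catalysed acetylation of the secondary C2–OH should outrun benzoyl migration and leaves the tertiary alcohol free.

Step 21
Reactants: 26 silyl-protected triester
Product: 27 target: 2α-acetoxy-10β-benzoyloxy-6α-(4-hydroxybenzoyloxy)dauc-8-en-4β-ol
Conditions: TBAF, AcOH, THF, 0 °C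
Reagents that add atoms: none
Why: Acetic-acid-buffered fluoride removes the aryl silyl ether rapidly because phenoxide is a good leaving group, without ester cleavage or migration.

Compound list
1 | but-2-yn-1-ol | CC#CCO | starting material
2 | sodium cyclic alkenylaluminate (Al on C3, two 2-methoxyethoxy ligands) | CC1=CCO[Al-]1(OCCOC)OCCOC.[Na+] | intermediate
3 | (Z)-3-iodobut-2-en-1-ol | C/C(I)=C/CO | intermediate
4 | (Z)-3-iodobut-2-enal | C/C(I)=C/C=O | intermediate
5 | (3S,4Z)-5-iodo-1-(trimethylsilyl)hex-4-en-1-yn-3-ol | C/C(I)=C/[C@H](O)C#C[Si](C)(C)C | intermediate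
6 | (3S,4Z)-5-methyl-1-(trimethylsilyl)octa-4,7-dien-1-yn-3-ol | C=CC/C(C)=C\[C@H](O)C#C[Si](C)(C)C | intermediate
7 | (3S,4Z)-5-methylocta-4,7-dien-1-yn-3-ol | C=CC/C(C)=C\[C@H](O)C#C | intermediate
8 | cyclic (Z)-alkenylmagnesium alkoxide | C=CC/C(C)=C\[C@H](O1)C(C)=C[Mg]1 | intermediate
9 | (1Z,3S,4Z)-1-iodo-2,5-dimethylocta-1,4,7-trien-3-ol | C=CC/C(C)=C\[C@H](O)/C(C)=C\I | intermediate
10 | TBS ether of 9 | C=CC/C(C)=C\[C@H](O[Si](C)(C)C(C)(C)C)/C(C)=C\I | intermediate
11 | (1Z,3S,4Z)-3-(TBSO)-1-(4-methoxybenzyloxy)-2,5-dimethylocta-1,4,7-triene | C=CC/C(C)=C\[C@H](O[Si](C)(C)C(C)(C)C)/C(C)=C\OCc1ccc(OC)cc1 | intermediate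
12 | (3E,6Z,8S,9Z)-8-(TBSO)-10-(4-methoxybenzyloxy)-6,9-dimethyldeca-3,6,9-trien-2-one | CC(=O)/C=C/C/C(C)=C\[C@H](O[Si](C)(C)C(C)(C)C)/C(C)=C\OCc1ccc(OC)cc1 | intermediate
13 | (3R,4S)-trans-epoxy ketone of 12 | CC(=O)[C@@H]1O[C@H]1C/C(C)=C\[C@H](O[Si](C)(C)C(C)(C)C)/C(C)=C\OCc1ccc(OC)cc1 | intermediate
14 | epoxy enol silane (TES enol ether of 13 at the methyl side) | C=C(O[Si](CC)(CC)CC)[C@@H]1O[C@H]1C/C(C)=C\[C@H](O[Si](C)(C)C(C)(C)C)/C(C)=C\OCc1ccc(OC)cc1 | intermediate
15 | monocyclic C2-oxocarbenium triflate (ring B closed, enol silane intact) | C=C(O[Si](CC)(CC)CC)[C@@H]1[C@@H](O[Si](CC)(CC)CC)CC(C)=C[C@H](O[Si](C)(C)C(C)(C)C)[C@@]1(C)C=[O+]Cc1ccc(OC)cc1.[O-]S(=O)(=O)C(F)(F)F | intermediate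
16 | trans-hydroazulen-4-one (1β-CH3, 5α-H, 2α-OPMB, 6α-OTES, 8-CH3, 10β-OTBS) | COc1ccc(cc1)CO[C@H]1CC(=O)[C@@H]2[C@@H](O[Si](CC)(CC)CC)CC(C)=C[C@H](O[Si](C)(C)C(C)(C)C)[C@@]12C | intermediate
17 | 2α-OPMB-6α-OTES-10β-OTBS-dauc-8-en-4β-ol | COc1ccc(cc1)CO[C@H]1C[C@@](O)(C(C)C)[C@@H]2[C@@H](O[Si](CC)(CC)CC)CC(C)=C[C@H](O[Si](C)(C)C(C)(C)C)[C@@]12C | intermediate
18 | 2α-OPMB-10β-OTBS-dauc-8-ene-4β,6α-diol | COc1ccc(cc1)CO[C@H]1C[C@@](O)(C(C)C)[C@@H]2[C@@H](O)CC(C)=C[C@H](O[Si](C)(C)C(C)(C)C)[C@@]12C | intermediate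
19 | 4-hydroxybenzoic acid | OC(=O)c1ccc(O)cc1 | starting material
20 | triisopropylsilyl 4-(triisopropylsilyloxy)benzoate | CC(C)[Si](C(C)C)(C(C)C)OC(=O)c1ccc(O[Si](C(C)C)(C(C)C)C(C)C)cc1 | intermediate
21 | 4-(triisopropylsilyloxy)benzoic acid | CC(C)[Si](C(C)C)(C(C)C)Oc1ccc(cc1)C(O)=O | intermediate
22 | 6α-[4-(TIPSO)benzoyloxy]-2α-OPMB-10β-OTBS-dauc-8-en-4β-ol | COc1ccc(cc1)CO[C@H]1C[C@@](O)(C(C)C)[C@@H]2[C@@H](OC(=O)c3ccc(O[Si](C(C)C)(C(C)C)C(C)C)cc3)CC(C)=C[C@H](O[Si](C)(C)C(C)(C)C)[C@@]12C | intermediate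
23 | 6α-[4-(TIPSO)benzoyloxy]-2α-OPMB-dauc-8-ene-4β,10β-diol | COc1ccc(cc1)CO[C@H]1C[C@@](O)(C(C)C)[C@@H]2[C@@H](OC(=O)c3ccc(O[Si](C(C)C)(C(C)C)C(C)C)cc3)CC(C)=C[C@H](O)[C@@]12C | intermediate
24 | 10β-benzoyloxy-6α-[4-(TIPSO)benzoyloxy]-2α-OPMB-dauc-8-en-4β-ol | COc1ccc(cc1)CO[C@H]1C[C@@](O)(C(C)C)[C@@H]2[C@@H](OC(=O)c3ccc(O[Si](C(C)C)(C(C)C)C(C)C)cc3)CC(C)=C[C@H](OC(=O)c3ccccc3)[C@@]12C | intermediate
25 | 10β-benzoyloxy-6α-[4-(TIPSO)benzoyloxy]dauc-8-ene-2α,4β-diol | O[C@H]1C[C@@](O)(C(C)C)[C@@H]2[C@@H](OC(=O)c3ccc(O[Si](C(C)C)(C(C)C)C(C)C)cc3)CC(C)=C[C@H](OC(=O)c3ccccc3)[C@@]12C | intermediate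
26 | 2α-acetoxy-10β-benzoyloxy-6α-[4-(TIPSO)benzoyloxy]dauc-8-en-4β-ol | CC(=O)O[C@H]1C[C@@](O)(C(C)C)[C@@H]2[C@@H](OC(=O)c3ccc(O[Si](C(C)C)(C(C)C)C(C)C)cc3)CC(C)=C[C@H](OC(=O)c3ccccc3)[C@@]12C | intermediate
27 | 2α-acetoxy-10β-benzoyloxy-6α-(4-hydroxybenzoyloxy)dauc-8-en-4β-ol (CNP0316187.1) | CC(=O)O[C@H]1C[C@@](O)(C(C)C)[C@@H]2[C@@H](OC(=O)c3ccc(O)cc3)CC(C)=C[C@H](OC(=O)c3ccccc3)[C@@]12C | target

Total step count: 21. Longest linear sequence: 20 (steps 1–14 and 16–21).

Steps most likely to fail

1. Step 12 (the labelled step). The silyl triflate may ionise the doubly allylic C10–O bond. The silylated epoxide may collapse by a 1,2-hydride shift. The sequence may also stop after the first C–C bond, or close through oxygen.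
The fallback uses known reactions and makes the two bonds one at a time. It sets out from 13 and returns at 16.
- SmI2 in THF/MeOH at −90 °C reductively cleaves the α-C–O bond of the epoxy ketone to the β-hydroxy ketone F1.
- TESCl/imidazole gives the TES ether F2.
- TMSOTf/Et3N under equilibrating conditions gives the internal (Z)-trimethylsilyl enol ether F3.
- An intramolecular anodic olefin coupling of the two enol ethers (RVC anode, LiClO4, 2,6-lutidine, MeOH/CH2Cl2) followed by mild acid hydrolysis of the mixed acetal joins C5 to C1 and gives the cycloheptene keto aldehyde F4.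
- A separate intramolecular aldol addition of the kinetic methyl-ketone enolate (LiHMDS, −78 °C) closes ring A to the 2α-hydroxy hydroazulenone F5.
- PMB trichloroacetimidate with catalytic La(OTf)3 returns 16.

2. Step 10. Deprotonation of the doubly activated C7–H may move the enone double bond into conjugation with C8=C9 before epoxidation. Catalyst control of the face may also be incomplete.
The fallback avoids enone 12 altogether. It sets out from 11 and returns at 13.
- Cross metathesis of 11 with (S)-but-3-en-2-ol (Hoveyda–Grubbs II) gives the (E)-allylic alcohol F6.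
- Sharpless asymmetric epoxidation of the matched pair (Ti(Oi-Pr)4, L-(+)-DIPT, TBHP, 4 Å MS, CH2Cl2, −20 °C) gives the epoxy alcohol F7.
- Dess–Martin oxidation buffered with NaHCO3 removes the auxiliary carbinol centre and gives 13.

3. Step 13. Enolisation may be followed by β-elimination of the C2 or C6 oxygen substituent. β-Hydride transfer from the secondary Grignard reagent may reduce the ketone instead of adding to it.
The fallback sets out from 16 and returns at 17.
- An sp2 nucleophile without β-hydrogens, isopropenylmagnesium bromide with CeCl3 in THF at −78 °C, gives the 4α-isopropenyl carbinol F8.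
- Chemoselective homogeneous hydrogenation of the 1,1-disubstituted alkene (H2, RhCl(PPh3)3, benzene/EtOH) gives 17 and leaves the trisubstituted ring alkene untouched.

Further compounds
F1 | step 12 | (4S,6Z,8S,9Z)-4-hydroxy-8-(TBSO)-10-(4-methoxybenzyloxy)-6,9-dimethyldeca-6,9-dien-2-one | CC(=O)C[C@@H](O)C/C(C)=C\[C@H](O[Si](C)(C)C(C)(C)C)/C(C)=C\OCc1ccc(OC)cc1
F2 | step 12 | TES ether of F1 | CC(=O)C[C@@H](O[Si](CC)(CC)CC)C/C(C)=C\[C@H](O[Si](C)(C)C(C)(C)C)/C(C)=C\OCc1ccc(OC)cc1
F3 | step 12 | internal (Z)-trimethylsilyl enol ether of F2 | C/C(O[Si](C)(C)C)=C/[C@@H](O[Si](CC)(CC)CC)C/C(C)=C\[C@H](O[Si](C)(C)C(C)(C)C)/C(C)=C\OCc1ccc(OC)cc1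
F4 | step 12 | cycloheptene keto aldehyde (C5-acetyl, C1-methyl, C1-formyl, 6α-OTES, 10β-OTBS) | CC(=O)[C@@H]1[C@@H](O[Si](CC)(CC)CC)CC(C)=C[C@H](O[Si](C)(C)C(C)(C)C)[C@@]1(C)C=O
F5 | step 12 | 2α-hydroxy trans-hydroazulen-4-one (6α-OTES, 10β-OTBS) | O[C@H]1CC(=O)[C@@H]2[C@@H](O[Si](CC)(CC)CC)CC(C)=C[C@H](O[Si](C)(C)C(C)(C)C)[C@@]12C
F6 | step 10 | (2S,3E,6Z,8S,9Z)-8-(TBSO)-10-(4-methoxybenzyloxy)-6,9-dimethyldeca-3,6,9-trien-2-ol | C[C@H](O)/C=C/C/C(C)=C\[C@H](O[Si](C)(C)C(C)(C)C)/C(C)=C\OCc1ccc(OC)cc1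
F7 | step 10 | trans-3,4-epoxy alcohol of F6 (epoxide as in 13, carbinol S) | C[C@H](O)[C@@H]1O[C@H]1C/C(C)=C\[C@H](O[Si](C)(C)C(C)(C)C)/C(C)=C\OCc1ccc(OC)cc1
F8 | step 13 | 4α-isopropenyl-4β-hydroxy analogue of 17 | COc1ccc(cc1)CO[C@H]1C[C@@](O)(C(C)=C)[C@@H]2[C@@H](O[Si](CC)(CC)CC)CC(C)=C[C@H](O[Si](C)(C)C(C)(C)C)[C@@]12C
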